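Ring A is built last, on the finished twelve-membered lactone (ring D). The plan exploits the match between arene C1 (OMe), C2 (H), C6 (lactone carbonyl) and C5 (chain) and C4, C3, C5 and C6 of a 4-methoxy-2-pyrone-5-carboxylate, while C3 (O) and C4 (CH2) are the two carbons of an ynol ether. A single cycloaddition with loss of CO2 joins C2–C3 and C4–C5 and delivers the pentasubstituted benzene. Its precursors are a pyrone grown in two steps on the β-keto macrolactone and a triisopropylsilyl ynol ether that carries both carbon stereocentres of ring C as a cyclic methyl ketal. Desilylation and acid-catalysed ketal exchange then close ring B.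

Key step: step 12

Remark: ring A = arene (C1 OMe, C2 H, C3 O, C4 CH2, C5 chain, C6 C=O), ring B = dihydropyran, ring C = tetrahydrofuran, ring D = macrolactone. Compounds 20–27 are carried as epimer mixtures at the ketal carbon, which is harmless because step 14 resets that centre. Enantiopure (S)-4-methyldihydrofuran-2(3H)-one is taken as purchasable.

**Fragment 1: pyrone on the macrolactone (steps 1–7)**

Step 1
Reactants: 1 1-bromo-5-chloropentane; 2 (R)-propylene oxide
Product: 4 (R)-8-chlorooctan-2-ol, via 5-chloropentylmagnesium bromide 3 (not isolated)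
Conditions: Mg, THF, 25–35 °C; then CuI (10 mol %), 2, THF, −30 → 0 °C; aq. NH4Cl
Reagents that add atoms: none
Why: Magnesium inserts selectively into the C–Br bond and the CuI-catalysed Grignard opening of the epoxide is an SN2 attack at the unsubstituted carbon, so the C–O stereocentre of 2 passes unchanged into 4 as the R carbinol of ring D.

Step 2
Reactants: 4 (R)-8-chlorooctan-2-ol
Product: 5 (R)-8-iodooctan-2-ol
Conditions: NaI (3 equiv), acetone, reflux
Reagents that add atoms: sodium iodide [Na+].[I-]
Why: Finkelstein reaction, in which precipitation of NaCl drives the exchange at the primary carbon and supplies the leaving group that an unactivated enolate alkylation needs, with the remote carbinol untouched.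

Step 3
Reactants: 5 (R)-8-iodooctan-2-ol
Product: 6 (R)-triethyl[(8-iodooctan-2-yl)oxy]silane
Conditions: Et3SiCl, imidazole, CH2Cl2, 0 → 23 °C
Reagents that add atoms: chlorotriethylsilane CC[Si](Cl)(CC)CC
Why: Imidazole-promoted silylation masks the only acidic proton before the dienolate step, and the triethylsilyl group is chosen because it comes off in the acidic work-up of step 4.

Step 4
Reactants: 7 2,2,6-trimethyl-4H-1,3-dioxin-4-one; 6 (R)-triethyl[(8-iodooctan-2-yl)oxy]silane
Product: 10 6-[(8R)-8-hydroxynonyl]-2,2-dimethyl-4H-1,3-dioxin-4-one, via lithium dienolate 8 (not isolated), via triethylsilyl ether 9 (not isolated)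
Conditions: 7 (2.0 equiv), LiN(iPr)2 (1.9 equiv), THF–DMPU (5:1), −78 °C; 6, −78 → −20 °C; then 1 M HCl, THF, 23 °C
Reagents that add atoms: none
Why: Vinylogous enolate alkylation, in which the extended lithium dienolate reacts with primary iodides at its exocyclic γ-carbon in the presence of DMPU, and dilute HCl then cleaves the silyl ether while the dioxinone, which fragments only on heating, survives.

Step 5
Reactants: 10 6-[(8R)-8-hydroxynonyl]-2,2-dimethyl-4H-1,3-dioxin-4-one
Product: 12 (12R)-12-methyl-1-oxacyclododecane-2,4-dione, via acylketene 11 (not isolated)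
Conditions: PhMe, 110 °C, syringe-pump addition (final 1 mM)
Reagents that add atoms: none
Why: Thermal retro-[4+2] of the dioxinone releases acetone and an acylketene that the tethered secondary alcohol captures under pseudo-high dilution (acylketene macrolactonisation), forming the acyl–O bond so that the R centre is retained.

Step 6
Reactants: 12 (12R)-12-methyl-1-oxacyclododecane-2,4-dione; 13 malonyl dichloride
Product: 14 4-hydroxy-2-pyrone fused at C5–C6 to the (R)-12-membered lactone (lactone C=O on pyrone C5, heptamethylene chain on pyrone C6)
Conditions: 13 (1.2 equiv), CH2Cl2, 0 → 40 °C, N2 sweep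
Reagents that add atoms: none
Why: Known pyrone annulation of β-keto esters with malonyl dichloride, in which C-acylation at the α-carbon and O-acylation of the ketone enol by the second acid chloride (in either order) close the 4-hydroxy-2-pyrone and place the lactone carbonyl on C5 and the chain on C6.

Step 7
Reactants: 14 4-hydroxy-2-pyrone fused to the (R)-12-membered lactone
Product: 15 4-methoxy-2-pyrone fused at C5–C6 to the (R)-12-membered lactone
Conditions: Me2SO4, K2CO3, acetone, 23 → 50 °C
Reagents that add atoms: dimethyl sulfate COS(=O)(=O)OC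
Why: O-alkylation of the vinylogous acid with a hard methylating agent and K2CO3 in acetone is the standard entry to 4-methoxy-2-pyrones and favours the 4-oxygen over the ring carbonyl oxygen.

**Fragment 2: siloxyalkyne (steps 8–11)**

Step 8
Reactants: 16 (S)-4-methyldihydrofuran-2(3H)-one; 17 propargyl bromide
Product: 19 (3S,4S)-4-methyl-3-(prop-2-yn-1-yl)dihydrofuran-2(3H)-one (trans), via lithium enolate 18 (not isolated)
Conditions: LiN(iPr)2, THF, −78 °C; 17, −78 → −40 °C
Reagents that add atoms: none
Why: Lactone enolate alkylation under 1,2-induction, in which the electrophile approaches the planar enolate anti to the C4 methyl group and so sets the new C3 centre S (trans), the relationship required between the ring B/C fusion carbon and the methyl-bearing carbon of ring C.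

Step 9
Reactants: 19 (3S,4S)-4-methyl-3-(prop-2-yn-1-yl)dihydrofuran-2(3H)-one
Product: 20 (3S,4S)-2,4-dimethyl-3-(prop-2-yn-1-yl)tetrahydrofuran-2-ol (lactol, in equilibrium with its hydroxy ketone)
Conditions: MeLi (2.1 equiv), Et2O, −78 °C; aq. NH4Cl
Reagents that add atoms: methyllithium [Li]C
Why: One equivalent of MeLi deprotonates the alkyne and the other adds once to the lactone carbonyl (1,2-addition), because the lithium hemiketal alkoxide does not collapse at −78 °C, and neither carbon stereocentre is touched.

Step 10
Reactants: 20 (3S,4S)-2,4-dimethyl-3-(prop-2-yn-1-yl)tetrahydrofuran-2-ol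
Product: 21 (3S,4S)-2-methoxy-2,4-dimethyl-3-(prop-2-yn-1-yl)tetrahydrofuran
Conditions: MeOH, PPTS (5 mol %), 3 Å MS, 23 °C; Et3N quench
Reagents that add atoms: methanol CO
Why: Acid-catalysed ketalisation through the cyclic oxocarbenium ion replaces OH by OMe and removes the last acidic proton and the latent ketone before the ynolate chemistry, while any equilibration at C3 favours the wanted trans C3/C4 arrangement.

Step 11
Reactants: 21 (3S,4S)-2-methoxy-2,4-dimethyl-3-(prop-2-yn-1-yl)tetrahydrofuran
Product: 24 ({3-[(3S,4S)-2-methoxy-2,4-dimethyltetrahydrofuran-3-yl]prop-1-yn-1-yl}oxy)triisopropylsilane, via lithium acetylide 22 (not isolated), via lithium ynolate 23 (not isolated)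
Conditions: n-BuLi, THF, −78 °C; t-BuOOLi (from t-BuOOH + LiN(SiMe3)2), −78 → 0 °C; TIPSOTf, −78 → 0 °C
Reagents that add atoms: lithium tert-butyl peroxide CC(C)(C)OO[Li]; triisopropylsilyl trifluoromethanesulfonate CC(C)[Si](OS(=O)(=O)C(F)(F)F)(C(C)C)C(C)C
Why: Known acetylide oxidation, in which the lithium acetylide attacks the O–O bond of t-BuOOLi to give the ynolate and the hard, bulky silyl triflate captures it on oxygen to give a chromatographable ynol ether, with the basic medium keeping the ketal intact.

**Union and endgame (steps 12–14)**

Step 12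
Reactants: 15 4-methoxy-2-pyrone fused to the (R)-12-membered lactone; 24 triisopropylsilyl ynol ether
Product: 26 macrolide arene bearing OTIPS at C3 and the [(3S,4S)-2-methoxy-2,4-dimethyltetrahydrofuran-3-yl]methyl group at C4, via bridged lactone 25 (not isolated)
Conditions: 24 (1.5 equiv), 2,6-di-tert-butyl-4-methylpyridine (0.2 equiv), PhMe (0.5 M), sealed tube, 140 °C
Reagents that add atoms: none
Why: Proposed new method: the ynol ether is the electron-rich 2π partner and the pyrone the electron-poor 4π partner, so the CH2-bearing alkyne carbon (β to oxygen, largest HOMO coefficient) bonds to pyrone C6, which is β to the C5 ester and δ to the ring carbonyl, while the silyloxy-bearing carbon bonds to pyrone C3, either in concert or through a ketenium/dienolate ion pair that collapses at C3. The 2-oxabicyclo[2.2.2]octadienone 25 then expels CO2 by retro-[4+2] at the reaction temperature, which makes the sequence irreversible and closes ring A in an intermolecular six-membered [4+2] mode (bonds C2–C3 and C4–C5). The closest known reaction types are the inverse-demand cycloaddition/decarboxylation of 2-pyrone-5-carboxylates with ynamines, ketene acetals and enol ethers and the AgNTf2-catalysed cycloadditions of siloxyalkynes with enones and 1,2-diazines, whereas a 4-alkoxy-6-alkyl pyrone carboxylate has not been paired with a siloxyalkyne. No stereocentre is created, because the two bridgehead centres of 25 vanish on aromatisation and the three existing centres lie outside the reacting π systems. The only selectivity needed is regiochemical (O at C3, CH2 at C4), and it is secured by the matched polarity above, which the 4-methoxy group reinforces by making C3 the nucleophilic diene terminus even though it lowers the rate. The hindered pyridine keeps ketal and ynol ether free of adventitious acid, the bulky silyl group suppresses migration to a silylketene, and AgNTf2 (5 mol %, ClCH2CH2Cl, 40 °C, same buffer) is the first variable to try if heat alone is too slow.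

Step 13
Reactants: 26 macrolide arene with C3 OTIPS
Product: 27 C3 phenol bearing the [(3S,4S)-2-methoxy-2,4-dimethyltetrahydrofuran-3-yl]methyl group at C4
Conditions: Bu4NF, AcOH (1:1), THF, 0 °C
Reagents that add atoms: none
Why: Fluoride-induced cleavage of an aryl silyl ether is fast at 0 °C, and the acetic acid buffer protonates the phenoxide as it forms without endangering the hindered macrolactone.

Step 14
Reactants: 27 C3 phenol
Product: 28 lasiodiplactone A
Conditions: camphor-10-sulfonic acid (10 mol %), CH2Cl2, 4 Å MS, 23 °C
Reagents that add atoms: none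
Why: Acid-catalysed transketalisation, in which ionisation of the methyl ketal gives the cyclic oxocarbenium ion and the C3 phenol, tethered through the C4 methylene on one face, captures it in a 6-exo closure that can only be cis-fused, so the adjacent S centre sets the ketal carbon S and the thermodynamic, anomerically stabilised ketal with the ring C methyl group on the convex face results while the sieves take up MeOH.

**Compound list**

1 | 1-bromo-5-chloropentane | ClCCCCCBr | starting material
2 | (R)-propylene oxide | C[C@@H]1CO1 | starting material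
3 | 5-chloropentylmagnesium bromide | ClCCCCC[Mg]Br | intermediate
4 | (R)-8-chlorooctan-2-ol | C[C@@H](O)CCCCCCCl | intermediate
5 | (R)-8-iodooctan-2-ol | C[C@@H](O)CCCCCCI | intermediate
6 | (R)-triethyl[(8-iodooctan-2-yl)oxy]silane | CC[Si](CC)(CC)O[C@H](C)CCCCCCI | intermediate
7 | 2,2,6-trimethyl-4H-1,3-dioxin-4-one | CC1=CC(=O)OC(C)(C)O1 | starting material
8 | lithium dienolate of 7 (4-lithiooxy-2,2-dimethyl-6-methylene-1,3-dioxine) | [Li]OC1=CC(=C)OC(C)(C)O1 | intermediate
9 | 2,2-dimethyl-6-[(8R)-8-(triethylsilyloxy)nonyl]-4H-1,3-dioxin-4-one | CC[Si](CC)(CC)O[C@H](C)CCCCCCCC1=CC(=O)OC(C)(C)O1 | intermediate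
10 | 6-[(8R)-8-hydroxynonyl]-2,2-dimethyl-4H-1,3-dioxin-4-one | C[C@@H](O)CCCCCCCC1=CC(=O)OC(C)(C)O1 | intermediate
11 | (R)-11-hydroxy-3-oxododec-1-en-1-one (acylketene) | C[C@@H](O)CCCCCCCC(=O)C=C=O | intermediate
12 | (12R)-12-methyl-1-oxacyclododecane-2,4-dione | C[C@@H]1CCCCCCCC(=O)CC(=O)O1 | intermediate
13 | malonyl dichloride | O=C(Cl)CC(=O)Cl | starting material
14 | 4-hydroxy-2-pyrone fused at C5–C6 to the (R)-12-membered lactone | OC1=CC(=O)OC2=C1C(=O)O[C@H](C)CCCCCCC2 | intermediate
15 | 4-methoxy-2-pyrone fused at C5–C6 to the (R)-12-membered lactone | COC1=CC(=O)OC2=C1C(=O)O[C@H](C)CCCCCCC2 | intermediate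
16 | (S)-4-methyldihydrofuran-2(3H)-one | O=C1C[C@H](C)CO1 | starting material
17 | propargyl bromide | C#CCBr | starting material
18 | lithium enolate of 16 | [Li]OC1=C[C@H](C)CO1 | intermediate
19 | (3S,4S)-4-methyl-3-(prop-2-yn-1-yl)dihydrofuran-2(3H)-one | C#CC[C@H]1[C@H](C)COC1=O | intermediate
20 | (3S,4S)-2,4-dimethyl-3-(prop-2-yn-1-yl)tetrahydrofuran-2-ol | C#CC[C@H]1[C@H](C)COC1(C)O | intermediate
21 | (3S,4S)-2-methoxy-2,4-dimethyl-3-(prop-2-yn-1-yl)tetrahydrofuran | C#CC[C@H]1[C@H](C)COC1(C)OC | intermediate
22 | lithium acetylide of 21 | [Li]C#CC[C@H]1[C@H](C)COC1(C)OC | intermediate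
23 | lithium ynolate derived from 21 | [Li]OC#CC[C@H]1[C@H](C)COC1(C)OC | intermediate
24 | ({3-[(3S,4S)-2-methoxy-2,4-dimethyltetrahydrofuran-3-yl]prop-1-yn-1-yl}oxy)triisopropylsilane | CC(C)[Si](OC#CC[C@H]1[C@H](C)COC1(C)OC)(C(C)C)C(C)C | intermediate
25 | 2-oxabicyclo[2.2.2]octa-5,7-dien-3-one adduct of 15 and 24 (bridgeheads = pyrone C3 and C6) | O=C1OC23CCCCCCC[C@@H](C)OC(=O)C2=C(OC)C1C(O[Si](C(C)C)(C(C)C)C(C)C)=C3C[C@H]1[C@H](C)COC1(C)OC | intermediate
26 | macrolide arene with C3 OTIPS and the tetrahydrofuran methyl ketal on the C4 methylene | COc1cc(O[Si](C(C)C)(C(C)C)C(C)C)c(C[C@H]3[C@H](C)COC3(C)OC)c2c1C(=O)O[C@H](C)CCCCCCC2 | intermediate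
27 | C3 phenol of 26 | COc1cc(O)c(C[C@H]3[C@H](C)COC3(C)OC)c2c1C(=O)O[C@H](C)CCCCCCC2 | intermediate
28 | lasiodiplactone A (R at the lactone carbinol; S at the ring B/C fusion CH, at the methyl-bearing CH of ring C and at the ketal carbon) | COc1cc2c(c3c1C(=O)O[C@H](C)CCCCCCC3)C[C@H]1[C@H](C)CO[C@@]1(C)O2 | target

Total step count: 14. Longest linear sequence: 10 steps (1–7, then 12–14). Fragment 2 takes 4 steps (8–11).

**Steps most likely to fail**

1. Step 12. The cycloaddition may be too slow, because the 4-methoxy group and the fully substituted diene terminus damp the electron demand. Silyl migration or oligomerisation of the ynol ether, or acid-triggered loss of methanol from the ketal, could then take over.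

   The fallback uses known chemistry: an alkene dienophile at the carboxylic acid oxidation level, with aromatisation by elimination. It sets out from 21 (with 15) and returns at 27.
   - The ynolate 23 is generated from 21 as in step 11 but quenched with HCl in MeOH. This is the last stage of the Kowalski ester homologation, and ketal exchange with MeOH is degenerate. It should give methyl 3-[(3S,4S)-2-methoxy-2,4-dimethyltetrahydrofuran-3-yl]propanoate F1.
   - LiN(iPr)2 and t-BuMe2SiCl in THF–DMPU at −78 °C convert this ester into the tert-butyldimethylsilyl methyl ketene acetal F2, a much stronger nucleophile than the ynol ether.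
   - Heating it with 15 in toluene is the established inverse-demand Diels–Alder reaction of a 2-pyrone-5-carboxylate with a ketene acetal, followed by CO2 loss. It should give the cyclohexa-1,3-diene mixed silyl methyl ketal F3.
   - Immediate treatment with Bu4NF/AcOH collapses the mixed ketal to the dienone, which tautomerises to phenol 27.

2. Step 5. Intermolecular capture of the acylketene (dimerisation, oligomerisation) may outrun closure of the strained twelve-membered ring.

   The fallback closes the ring at a C=C bond instead of the ester. It sets out from 7 and returns at 12.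
   - The dienolate 8 is alkylated with 5-iodopent-1-ene to give 6-(hex-5-en-1-yl)-2,2-dimethyl-4H-1,3-dioxin-4-one F4.
   - Thermolysis in toluene with commercial (R)-pent-4-en-2-ol traps the acylketene intermolecularly as (R)-pent-4-en-2-yl 3-oxonon-8-enoate F5.
   - Ring-closing metathesis with second-generation Grubbs catalyst in dilute CH2Cl2 gives the unsaturated twelve-membered β-keto lactone F6 (either alkene geometry).
   - Hydrogenation (H2, Pd/C, EtOAc) delivers 12.

3. Step 6. A second molecule of the bis-acid chloride may over-acylate the product, O-acylation may stall without ring closure, or the HCl set free may cause degradation.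

   The fallback separates the two bond formations. It sets out from 12 and returns at 14.
   - Soft enolisation with MgCl2 and pyridine in CH2Cl2 and C-acylation with methyl 3-chloro-3-oxopropanoate give methyl 3-[(12R)-12-methyl-2,4-dioxo-1-oxacyclododecan-3-yl]-3-oxopropanoate F7.
   - DBU in refluxing toluene then induces lactonisation of the ketone enol onto the methyl ester, the standard closure of 3,5-dioxo esters to 4-hydroxy-2-pyrones, to give 14.

Further compounds
F1 | step 12 | methyl 3-[(3S,4S)-2-methoxy-2,4-dimethyltetrahydrofuran-3-yl]propanoate | COC(=O)CC[C@H]1[C@H](C)COC1(C)OC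
F2 | step 12 | tert-butyldimethylsilyl methyl ketene acetal of F1 | COC(O[Si](C)(C)C(C)(C)C)=CC[C@H]1[C@H](C)COC1(C)OC
F3 | step 12 | cyclohexa-1,3-diene mixed silyl methyl ketal (C3 sp3 with OMe and OTBS, C4 sp3 with H and the side chain) fused to the (R)-macrolactone | COC1=CC(OC)(O[Si](C)(C)C(C)(C)C)C(C[C@H]3[C@H](C)COC3(C)OC)C2=C1C(=O)O[C@H](C)CCCCCCC2
F4 | step 5 | 6-(hex-5-en-1-yl)-2,2-dimethyl-4H-1,3-dioxin-4-one | C=CCCCCC1=CC(=O)OC(C)(C)O1
F5 | step 5 | (R)-pent-4-en-2-yl 3-oxonon-8-enoate | C=CCCCCC(=O)CC(=O)O[C@H](C)CC=C
F6 | step 5 | (12R)-12-methyl-1-oxacyclododec-9-ene-2,4-dione | C[C@@H]1CC=CCCCCC(=O)CC(=O)O1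
F7 | step 6 | methyl 3-[(12R)-12-methyl-2,4-dioxo-1-oxacyclododecan-3-yl]-3-oxopropanoate | COC(=O)CC(=O)C1C(=O)CCCCCCC[C@@H](C)OC1=O
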